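**Strategy.** The strained nine-membered oxonene (O–C7–C6–C5–C4–C3–C2–C1–C10) is not closed at carbon. Instead, a ten-membered ring with sulfur between C4 and C5 is closed by thiolate alkylation and then contracted. In one operation the Ramberg–Bäcklund reaction of sulfone 31 deletes sulfur, forms the C4=C5 bond and fixes it as Z. It exploits the cis C7/C10 bridge of the tetrahydrofuran ring, which lets only the cis-fused episulfone form. Sulfone 31 carries the C1 ketone as a dimethyl ketal, C6–O as a PMB ether and C8/C12 as silyl ethers; its tetrahydrofuran core comes from (R)-citramalic acid by stereospecific epoxide opening. The Z alkene later takes the C4–C5 epoxide under direction from C6–OH.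

Key step: step 22

Remark: carbons keep the locants of the target (C1 ketone, C4/C5 epoxide, C6 lactone carbinol, C7 spiro carbon, C8 ester carbinol, C10 ether carbon, C11–C13 methylene-lactone carbons, C14/C15 methyls); the C4 configuration of the sulfone is lost in the key step and the (4S) epimer is the one made. PMB = 4-methoxybenzyl, TBS = tert-butyldimethylsilyl, TBDPS = tert-butyldiphenylsilyl, TES = triethylsilyl.

Step 1
Reactants: 1 (R)-citramalic acid
Product: 2 2-[(4R)-2,2,4-trimethyl-5-oxo-1,3-dioxolan-4-yl]acetic acid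
Conditions: Me2C(OMe)2, PPTS (cat.), CH2Cl2, rt
Reagents that add atoms: 2,2-dimethoxypropane, COC(C)(C)OC
Why: Acid-catalysed acetalisation ties the α-hydroxy acid pair (C10–OH and the C1 carboxyl) into a five-membered dioxolanone and leaves the C8 carboxyl free, so the two carboxyls are told apart without touching the C10 stereocentre taken from the chiral pool.

Step 2
Reactants: 2 2-[(4R)-2,2,4-trimethyl-5-oxo-1,3-dioxolan-4-yl]acetic acid; 3 4-methoxybenzyl propargyl ether
Product: 5 (5R)-5-[5-(4-methoxybenzyloxy)-2-oxopent-3-yn-1-yl]-2,2,5-trimethyl-1,3-dioxolan-4-one, via acid chloride 4 (not isolated)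
Conditions: (COCl)2, DMF (cat.), CH2Cl2, 0 °C → rt, evaporate; then 3, PdCl2(PPh3)2 (2 mol%), CuI (4 mol%), Et3N, THF, rt
Reagents that add atoms: none
Why: Acyl Sonogashira coupling of the acid chloride with the terminal alkyne should form the C7–C8 bond as an ynone under conditions too mild to open the dioxolanone.

Step 3
Reactants: 5 (5R)-5-[5-(4-methoxybenzyloxy)-2-oxopent-3-yn-1-yl]-2,2,5-trimethyl-1,3-dioxolan-4-one
Product: 6 (5R)-5-[(2S)-2-hydroxy-5-(4-methoxybenzyloxy)pent-3-yn-1-yl]-2,2,5-trimethyl-1,3-dioxolan-4-one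
Conditions: Ru(p-cymene)[(S,S)-TsNCHPhCHPhNH] (1 mol%), i-PrOH, rt
Reagents that add atoms: none
Why: Noyori asymmetric transfer hydrogenation of an alkynyl ketone, in which the (S,S)-diamine ruthenium hydride treats the alkynyl group as it treats an aryl group, should set C8 as (S) under catalyst control without base that could harm the ynone.

Step 4
Reactants: 6 (5R)-5-[(2S)-2-hydroxy-5-(4-methoxybenzyloxy)pent-3-yn-1-yl]-2,2,5-trimethyl-1,3-dioxolan-4-one
Product: 7 (5R)-5-[(2S)-2-(tert-butyldiphenylsilyloxy)-5-(4-methoxybenzyloxy)pent-3-yn-1-yl]-2,2,5-trimethyl-1,3-dioxolan-4-one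
Conditions: TBDPSCl, imidazole, DMAP (cat.), CH2Cl2, 0 °C → rt
Reagents that add atoms: tert-butyl(chloro)diphenylsilane, CC(C)(C)[Si](Cl)(c1ccccc1)c1ccccc1
Why: Imidazole-mediated silylation of the secondary propargylic alcohol protects C8–OH robustly and removes the hydroxyl that could otherwise open the dioxolanone to a γ-lactone.

Step 5
Reactants: 8 (R)-butane-1,3-diol
Product: 9 (R)-4-iodobutan-2-ol
Conditions: I2, PPh3, imidazole, CH2Cl2, 0 °C
Reagents that add atoms: iodine, II
Why: Garegg–Samuelsson (Appel-type) iodination is selective for the primary hydroxyl of the 1,3-diol and does not touch the C4 stereocentre.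

Step 6
Reactants: 9 (R)-4-iodobutan-2-ol
Product: 10 (R)-triethyl[(4-iodobutan-2-yl)oxy]silane
Conditions: TESCl, imidazole, CH2Cl2, 0 °C
Reagents that add atoms: chlorotriethylsilane, CC[Si](Cl)(CC)CC
Why: Standard silylation masks the C4 hydroxyl as an ether that tolerates an organolithium and can later be removed in the presence of the other silyl ethers.

Step 7
Reactants: 10 (R)-triethyl[(4-iodobutan-2-yl)oxy]silane; 7 (5R)-5-[(2S)-2-(tert-butyldiphenylsilyloxy)-5-(4-methoxybenzyloxy)pent-3-yn-1-yl]-2,2,5-trimethyl-1,3-dioxolan-4-one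
Product: 13 hydroxy ketone (C1 ketone; 10R tertiary alcohol; 8S OTBDPS; 4R OTES; C6≡C7 alkyne; C5 OPMB), via alkyllithium 11 (not isolated), via lithium hemiketal 12 (not isolated)
Conditions: 10, t-BuLi (2.0 equiv), Et2O–pentane, −78 °C; then 7, THF, −78 °C; AcOH, −78 °C → rt
Reagents that add atoms: none
Why: Iodine–lithium exchange followed by mono-addition of the alkyllithium to the lactone-type carbonyl forms the C1–C2 bond; the cyclic lithium hemiketal is stable at −78 °C and collapses to the ketone with loss of acetone only after the acidic quench, so a second addition is avoided and C10–OH is freed in the same operation.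

Step 8
Reactants: 13 hydroxy ketone
Product: 14 C1 dimethyl ketal of 13 (10R tertiary alcohol free)
Conditions: TMSOMe, TMSOTf (cat.), CH2Cl2, −78 → −30 °C; then K2CO3, MeOH, 0 °C
Reagents that add atoms: methoxytrimethylsilane, CO[Si](C)(C)C
Why: Noyori ketalisation (silyl triflate-catalysed exchange with methoxytrimethylsilane) is driven by formation of hexamethyldisiloxane, works on hindered ketones and is aprotic, so the triethylsilyl ether survives; the carbonate work-up removes any silyl group picked up by the tertiary hydroxyl.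

Step 9
Reactants: 14 C1 dimethyl ketal
Product: 15 propargylic alcohol (C5–OH free; otherwise as 14)
Conditions: DDQ, CH2Cl2–pH 7 buffer, 0 °C
Reagents that add atoms: none
Why: Oxidative cleavage of the PMB ether by DDQ (benzylic hydride abstraction, then hydrolysis) frees the C5 hydroxyl, while silyl ethers, alkyne and the slowly ionising α-oxygenated ketal do not react.

Step 10
Reactants: 15 propargylic alcohol
Product: 17 Z vinyl iodide (iodine on C7; cis to the C5 hydroxymethyl group), via alkenylaluminate 16 (not isolated)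
Conditions: NaAlH2(OCH2CH2OMe)2 (Red-Al), THF, 0 °C → rt; then I2, THF, −78 °C; aq. KNa tartrate
Reagents that add atoms: iodine, II
Why: Hydroxyl-directed trans-hydroalumination of the propargylic alcohol puts hydride on C6 and aluminium on C7 within a five-membered alkoxyaluminate, and iodinolysis with retention gives the 3-iodo-(Z)-allylic alcohol.

Step 11
Reactants: 18 2-bromoprop-2-en-1-ol
Product: 19 (2-bromoallyloxy)(tert-butyl)dimethylsilane
Conditions: TBSCl, imidazole, CH2Cl2, rt
Reagents that add atoms: tert-butyl(chloro)dimethylsilane, CC(C)(C)[Si](C)(C)Cl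
Why: Routine silylation protects the future C12 hydroxyl as the most labile of the three silyl ethers used.

Step 12
Reactants: 19 (2-bromoallyloxy)(tert-butyl)dimethylsilane
Product: 20 tert-butyldimethyl{[2-(4,4,5,5-tetramethyl-1,3,2-dioxaborolan-2-yl)prop-2-en-1-yl]oxy}silane
Conditions: B2pin2, PdCl2(PPh3)2 (3 mol%), PPh3, KOPh, toluene, 50 °C
Reagents that add atoms: bis(pinacolato)diboron, CC1(C)OB(OC1(C)C)B1OC(C)(C)C(C)(C)O1
Why: Miyaura borylation of the alkenyl bromide gives the 1,1-disubstituted alkenyl boronate (the C11–C13 unit) without an organolithium.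

Step 13
Reactants: 17 Z vinyl iodide; 20 alkenyl boronate
Product: 21 dienol (2E in chain terms: C11 on C7 cis to C5; C5–OH free)
Conditions: PdCl2(dppf) (5 mol%), K3PO4 (aq.), THF, 45 °C
Reagents that add atoms: none
Why: Suzuki–Miyaura coupling proceeds with retention at both sp2 carbons and tolerates the free hydroxyls, joining C7 to C11 with the alkene geometry that the later epoxide opening needs.

Step 14
Reactants: 21 dienol
Product: 23 tetrahydrofuran diol (ring O–C7–C8–C9–C10; 6R secondary and C5 primary hydroxyls), via epoxy alcohol 22 (not isolated)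
Conditions: Ti(OiPr)4 (0.3 equiv), D-(−)-DIPT (0.36 equiv), t-BuOOH, 4 Å MS, CH2Cl2, −20 °C; then CSA (cat.), CH2Cl2, 0 °C
Reagents that add atoms: tert-butyl hydroperoxide, CC(C)(C)OO
Why: Sharpless asymmetric epoxidation with the D-tartrate places oxygen on the face of C6=C7 that gives the (6R,7S) epoxy alcohol under reagent control, and acid-catalysed 5-exo opening by the C10 hydroxyl at the tertiary allylic C7 with inversion closes the tetrahydrofuran and sets C7 and C6 as in the target.

Step 15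
Reactants: 23 tetrahydrofuran diol
Product: 24 C5/C6 4-methoxybenzylidene acetal (both acetal epimers)
Conditions: 4-MeOC6H4CH(OMe)2, PPTS (cat.), CH2Cl2, rt
Reagents that add atoms: 4-methoxybenzaldehyde dimethyl acetal, COc1ccc(C(OC)OC)cc1
Why: Acid-catalysed transacetalisation forms the five-membered arylidene acetal of the 1,2-diol much faster than the α-oxygenated C1 ketal can ionise.

Step 16
Reactants: 24 4-methoxybenzylidene acetal
Product: 25 C6 PMB ether with free C5 primary alcohol
Conditions: i-Bu2AlH, CH2Cl2, −78 → −20 °C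
Reagents that add atoms: none
Why: In this regioselective reductive acetal opening the aluminium hydride binds the less hindered primary oxygen, so hydride delivery leaves the PMB group on the hindered C6 oxygen and frees C5–OH.

Step 17
Reactants: 25 C6 PMB ether with free C5 alcohol
Product: 26 C5 mesylate
Conditions: MsCl, Et3N, CH2Cl2, 0 °C
Reagents that add atoms: methanesulfonyl chloride, CS(=O)(=O)Cl
Why: Sulfonylation of the only free hydroxyl turns C5 into the electrophile for ring closure.

Step 18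
Reactants: 26 C5 mesylate
Product: 27 C5 mesylate with free (4R) alcohol
Conditions: HF·pyridine, pyridine, THF, 0 °C
Reagents that add atoms: none
Why: Buffered fluoride desilylation removes the secondary triethylsilyl ether much faster than the bulkier primary TBS and the TBDPS ethers, and is too weakly acidic to let the freed C4 hydroxyl exchange into the C1 ketal.

Step 19
Reactants: 27 C5 mesylate with free (4R) alcohol
Product: 28 (4S) thioacetate bearing the C5 mesylate
Conditions: PPh3, DIAD, AcSH, THF, 0 °C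
Reagents that add atoms: thioacetic acid, CC(=O)S
Why: The Mitsunobu reaction with thioacetic acid converts the unhindered secondary alcohol into the thioacetate with inversion, while the hindered primary mesylate is not displaced at 0 °C.

Step 20
Reactants: 28 (4S) thioacetate bearing the C5 mesylate
Product: 30 ten-membered cyclic sulfide (ring O–C7–C6–C5–S–C4–C3–C2–C1–C10), via caesium thiolate 29 (not isolated)
Conditions: Cs2CO3, MeOH–THF (degassed), 1 mM, rt → 40 °C
Reagents that add atoms: none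
Why: Methanolysis of the thioacetate releases the C4 thiolate, which should close the ring by intramolecular SN2 displacement of the C5 mesylate, helped by high dilution and by the cis C7/C10 substitution of the tetrahydrofuran that holds both arms on one face.

Step 21
Reactants: 30 ten-membered cyclic sulfide
Product: 31 ten-membered cyclic sulfone (C1 dimethyl ketal; C6 OPMB; C8 OTBDPS; C12 OTBS)
Conditions: (NH4)6Mo7O24·4H2O (cat.), 30% H2O2, EtOH, 0 °C → rt
Reagents that add atoms: hydrogen peroxide, OO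
Why: Molybdate-catalysed peroxide oxidation takes the sulfide through the sulfoxide to the sulfone and leaves the 1,1-disubstituted alkene, the PMB ether and the silyl ethers alone.

Step 22
Reactants: 31 ten-membered cyclic sulfone
Product: 34 Z-oxonene (C4=C5 in the nine-membered ring; C1 dimethyl ketal; C6 OPMB; C8 OTBDPS; C12 OTBS), via α-bromo sulfone 32 (not isolated), via episulfone 33 (not isolated)
Conditions: KOH/Al2O3, CBr2F2, t-BuOH–CH2Cl2, 5 °C → rt
Reagents that add atoms: none
Why: Hydroxide on alumina deprotonates the sulfone at the less hindered C5 methylene, the carbanion takes bromine from CBr2F2 to give 32, and a second deprotonation at C4 triggers 1,3-displacement of bromide to the thiirane 1,1-dioxide 33, which loses SO2 to leave the C4=C5 bond. This is the Ramberg–Bäcklund reaction in its one-flask halogenative form, whose closest precedent is the contraction of medium and large cyclic sulfones to cycloalkenes. The nine-membered oxonene is closed by a 3-exo-tet carbanion alkylation inside the existing ten-membered ring followed by cheletropic extrusion, so no new macrocyclisation is needed. No stereocentre is formed; the alkene geometry should be Z because C3 and C6 are tied through the tetrahydrofuran-bridged ring, only the cis-fused episulfone can form, and SO2 loss is stereospecific. The step needs bromination and closure to outrun β-elimination of the C6 ether and reaction at other acidic sites, which the poor leaving ability of the PMB oxide, the ketal mask on C1 and the absence of other acidic C–H bonds are expected to secure.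

Step 23
Reactants: 34 Z-oxonene with C1 dimethyl ketal
Product: 35 Z-oxonene C1 ketone
Conditions: PPTS, acetone–H2O, 50 °C
Reagents that add atoms: water, O
Why: Acid-catalysed ketal hydrolysis (exchange to acetone) unmasks the C1 ketone before any acid-labile epoxide exists, under conditions that silyl and PMB ethers tolerate.

Step 24
Reactants: 35 Z-oxonene C1 ketone
Product: 36 allylic alcohol (C6–OH free)
Conditions: DDQ, CH2Cl2–pH 7 buffer, 0 °C
Reagents that add atoms: none
Why: DDQ oxidative debenzylation frees the C6 hydroxyl that is to direct the epoxidation, leaving the silyl ethers and both alkenes untouched.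

Step 25
Reactants: 36 allylic alcohol
Product: 37 cis epoxy alcohol (4R,5S epoxide; C6–OH free)
Conditions: VO(acac)2 (5 mol%), t-BuOOH, CH2Cl2, 0 °C → rt
Reagents that add atoms: tert-butyl hydroperoxide, CC(C)(C)OO
Why: In this hydroxyl-directed vanadium-catalysed epoxidation the C6 vanadate ester delivers oxygen to the allylic trisubstituted C4=C5 bond on the face syn to C6–O, as is known for eight- and nine-membered Z-cycloalkenols, which sets C4 and C5; the homoallylic 1,1-disubstituted alkene reacts much more slowly and reversible hemiketal formation with the C1 ketone does not remove the directing alcohol.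

Step 26
Reactants: 37 cis epoxy alcohol
Product: 38 epoxy diol (C12–OH and C6–OH free; C8 OTBDPS kept)
Conditions: TBAF, AcOH (1:1), THF, 0 °C
Reagents that add atoms: none
Why: Fluoride desilylation removes the unhindered primary allylic TBS ether selectively over the neopentyl-like secondary TBDPS ether, and the acetic acid buffer suppresses Payne rearrangement of the epoxy alcohol.

Step 27
Reactants: 38 epoxy diol
Product: 41 spiro α-methylene-γ-lactone with C8 OTBDPS, via hydroxy enal 39 (not isolated), via lactol 40 (not isolated)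
Conditions: MnO2 (excess), CH2Cl2, rt
Reagents that add atoms: none
Why: MnO2 oxidises only the allylic primary alcohol, the enal is captured by the C6 hydroxyl as a five-membered lactol, and further oxidation of the lactol gives the lactone (oxidative lactonisation of a 2-methylene-1,4-diol), C8–O being still blocked.

Step 28
Reactants: 41 spiro lactone with C8 OTBDPS
Product: 42 spiro lactone with free C8 alcohol
Conditions: TBAF, AcOH (1:1), THF, rt
Reagents that add atoms: none
Why: Buffered fluoride desilylation frees C8–OH while the low alkoxide concentration should keep the lactone on O6 and leave the epoxide closed.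

Step 29
Reactants: 42 spiro lactone with free C8 alcohol; 43 methacrylic anhydride
Product: 44 target CNP0241021.1
Conditions: Et3N, DMAP, CH2Cl2, 0 °C → rt
Reagents that add atoms: none
Why: DMAP-catalysed acyl transfer from the anhydride esterifies the hindered secondary alcohol without opening the epoxide or the lactone.

**Compound list**

1 | (R)-citramalic acid, (2R)-2-hydroxy-2-methylbutanedioic acid | C[C@@](O)(CC(=O)O)C(=O)O | starting material
2 | 2-[(4R)-2,2,4-trimethyl-5-oxo-1,3-dioxolan-4-yl]acetic acid | C[C@]1(CC(=O)O)OC(C)(C)OC1=O | intermediate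
3 | 4-methoxybenzyl propargyl ether | C#CCOCc1ccc(OC)cc1 | starting material
4 | 2-[(4R)-2,2,4-trimethyl-5-oxo-1,3-dioxolan-4-yl]acetyl chloride | C[C@]1(CC(=O)Cl)OC(C)(C)OC1=O | intermediate
5 | (5R)-5-[5-(4-methoxybenzyloxy)-2-oxopent-3-yn-1-yl]-2,2,5-trimethyl-1,3-dioxolan-4-one | C[C@]1(CC(=O)C#CCOCc2ccc(OC)cc2)OC(C)(C)OC1=O | intermediate
6 | (5R)-5-[(2S)-2-hydroxy-5-(4-methoxybenzyloxy)pent-3-yn-1-yl]-2,2,5-trimethyl-1,3-dioxolan-4-one | C[C@]1(C[C@H](O)C#CCOCc2ccc(OC)cc2)OC(C)(C)OC1=O | intermediate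
7 | (5R)-5-[(2S)-2-(tert-butyldiphenylsilyloxy)-5-(4-methoxybenzyloxy)pent-3-yn-1-yl]-2,2,5-trimethyl-1,3-dioxolan-4-one | C[C@]1(C[C@H](O[Si](c2ccccc2)(c2ccccc2)C(C)(C)C)C#CCOCc2ccc(OC)cc2)OC(C)(C)OC1=O | intermediate
8 | (R)-butane-1,3-diol | C[C@@H](O)CCO | starting material
9 | (R)-4-iodobutan-2-ol | C[C@@H](O)CCI | intermediate
10 | (R)-triethyl[(4-iodobutan-2-yl)oxy]silane | C[C@@H](O[Si](CC)(CC)CC)CCI | intermediate
11 | [(3R)-3-(triethylsilyloxy)butyl]lithium | [Li]CC[C@@H](C)O[Si](CC)(CC)CC | intermediate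
12 | lithium salt of the cyclic hemiketal from addition of 11 to the ring carbonyl of 7 (C1 epimers) | C[C@@H](O[Si](CC)(CC)CC)CCC1([O-])OC(C)(C)O[C@]1(C)C[C@H](O[Si](c2ccccc2)(c2ccccc2)C(C)(C)C)C#CCOCc2ccc(OC)cc2.[Li+] | intermediate
13 | (2R,6R,8S)-8-(tert-butyldiphenylsilyloxy)-6-hydroxy-11-(4-methoxybenzyloxy)-6-methyl-2-(triethylsilyloxy)undec-9-yn-5-one (skeleton: 4R,8S,10R; C1 ketone) | C[C@@H](O[Si](CC)(CC)CC)CCC(=O)[C@](C)(O)C[C@H](O[Si](c1ccccc1)(c1ccccc1)C(C)(C)C)C#CCOCc1ccc(OC)cc1 | intermediate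
14 | (2R,6R,8S)-8-(tert-butyldiphenylsilyloxy)-5,5-dimethoxy-11-(4-methoxybenzyloxy)-6-methyl-2-(triethylsilyloxy)undec-9-yn-6-ol | C[C@@H](O[Si](CC)(CC)CC)CCC(OC)(OC)[C@](C)(O)C[C@H](O[Si](c1ccccc1)(c1ccccc1)C(C)(C)C)C#CCOCc1ccc(OC)cc1 | intermediate
15 | (4S,6R,10R)-4-(tert-butyldiphenylsilyloxy)-7,7-dimethoxy-6-methyl-10-(triethylsilyloxy)undec-2-yne-1,6-diol | C[C@@H](O[Si](CC)(CC)CC)CCC(OC)(OC)[C@](C)(O)C[C@H](O[Si](c1ccccc1)(c1ccccc1)C(C)(C)C)C#CCO | intermediate
16 | disodium alkenylaluminate of 15 (five-membered C5–O–Al–C7 ring; C10–O bound to a second hydridoaluminate) | C[C@@H](O[Si](CC)(CC)CC)CCC(OC)(OC)[C@](C)(O[Al-]([H])(OCCOC)OCCOC)C[C@H](O[Si](c1ccccc1)(c1ccccc1)C(C)(C)C)C1=CCO[Al-]1(OCCOC)OCCOC.[Na+].[Na+] | intermediate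
17 | (2Z,4S,6R,10R)-4-(tert-butyldiphenylsilyloxy)-3-iodo-7,7-dimethoxy-6-methyl-10-(triethylsilyloxy)undec-2-ene-1,6-diol | C[C@@H](O[Si](CC)(CC)CC)CCC(OC)(OC)[C@](C)(O)C[C@H](O[Si](c1ccccc1)(c1ccccc1)C(C)(C)C)/C(I)=C/CO | intermediate
18 | 2-bromoprop-2-en-1-ol | C=C(Br)CO | starting material
19 | (2-bromoallyloxy)(tert-butyl)dimethylsilane | CC(C)(C)[Si](C)(C)OCC(Br)=C | intermediate
20 | tert-butyldimethyl{[2-(4,4,5,5-tetramethyl-1,3,2-dioxaborolan-2-yl)prop-2-en-1-yl]oxy}silane | CC(C)(C)[Si](C)(C)OCC(=C)B1OC(C)(C)C(C)(C)O1 | intermediate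
21 | (2E,4S,6R,10R)-3-[3-(tert-butyldimethylsilyloxy)prop-1-en-2-yl]-4-(tert-butyldiphenylsilyloxy)-7,7-dimethoxy-6-methyl-10-(triethylsilyloxy)undec-2-ene-1,6-diol | C[C@@H](O[Si](CC)(CC)CC)CCC(OC)(OC)[C@](C)(O)C[C@H](O[Si](c1ccccc1)(c1ccccc1)C(C)(C)C)/C(C(=C)CO[Si](C)(C)C(C)(C)C)=C/CO | intermediate
22 | (6R,7S)-6,7-epoxide of 21 (2,3-epoxy alcohol; skeleton locants) | C[C@@H](O[Si](CC)(CC)CC)CCC(OC)(OC)[C@](C)(O)C[C@H](O[Si](c1ccccc1)(c1ccccc1)C(C)(C)C)[C@@]1(C(=C)CO[Si](C)(C)C(C)(C)C)O[C@@H]1CO | intermediate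
23 | tetrahydrofuran diol (4R,6R,7R,8S,10R): ring O–C7–C8–C9–C10; C10 bears CH3 and the C1 dimethyl ketal chain with 4-OTES; C8 OTBDPS; C7 bears C11(=CH2)CH2OTBS and C6H(OH)–C5H2OH; C6 and C1 branches cis | C[C@@H](O[Si](CC)(CC)CC)CCC(OC)(OC)[C@@]1(C)C[C@H](O[Si](c2ccccc2)(c2ccccc2)C(C)(C)C)[C@@](O1)(C(=C)CO[Si](C)(C)C(C)(C)C)[C@H](O)CO | intermediate
24 | C5/C6 4-methoxybenzylidene acetal of 23 (acetal carbon as both epimers) | C[C@@H](O[Si](CC)(CC)CC)CCC(OC)(OC)[C@@]1(C)C[C@H](O[Si](c2ccccc2)(c2ccccc2)C(C)(C)C)[C@@](O1)(C(=C)CO[Si](C)(C)C(C)(C)C)[C@H]1COC(c2ccc(OC)cc2)O1 | intermediate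
25 | C6 PMB ether with free C5 alcohol (4R,6R,7R,8S,10R) | C[C@@H](O[Si](CC)(CC)CC)CCC(OC)(OC)[C@@]1(C)C[C@H](O[Si](c2ccccc2)(c2ccccc2)C(C)(C)C)[C@@](O1)(C(=C)CO[Si](C)(C)C(C)(C)C)[C@H](OCc2ccc(OC)cc2)CO | intermediate
26 | C5 mesylate of 25 | C[C@@H](O[Si](CC)(CC)CC)CCC(OC)(OC)[C@@]1(C)C[C@H](O[Si](c2ccccc2)(c2ccccc2)C(C)(C)C)[C@@](O1)(C(=C)CO[Si](C)(C)C(C)(C)C)[C@H](OCc2ccc(OC)cc2)COS(C)(=O)=O | intermediate
27 | C5 mesylate with free (4R) alcohol | C[C@@H](O)CCC(OC)(OC)[C@@]1(C)C[C@H](O[Si](c2ccccc2)(c2ccccc2)C(C)(C)C)[C@@](O1)(C(=C)CO[Si](C)(C)C(C)(C)C)[C@H](OCc2ccc(OC)cc2)COS(C)(=O)=O | intermediate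
28 | (4S) thioacetate bearing the C5 mesylate | C[C@H](SC(C)=O)CCC(OC)(OC)[C@@]1(C)C[C@H](O[Si](c2ccccc2)(c2ccccc2)C(C)(C)C)[C@@](O1)(C(=C)CO[Si](C)(C)C(C)(C)C)[C@H](OCc2ccc(OC)cc2)COS(C)(=O)=O | intermediate
29 | caesium (4S) thiolate bearing the C5 mesylate | C[C@H]([S-])CCC(OC)(OC)[C@@]1(C)C[C@H](O[Si](c2ccccc2)(c2ccccc2)C(C)(C)C)[C@@](O1)(C(=C)CO[Si](C)(C)C(C)(C)C)[C@H](OCc2ccc(OC)cc2)COS(C)(=O)=O.[Cs+] | intermediate
30 | ten-membered cyclic sulfide (4S,6S,7R,8S,10R), ring O–C7–C6–C5–S–C4–C3–C2–C1–C10 bridged by the tetrahydrofuran | CC(C)(C)[Si](c1ccccc1)(c1ccccc1)O[C@H]1C[C@@]2(C)O[C@]1(C(=C)CO[Si](C)(C)C(C)(C)C)[C@H](OCc1ccc(OC)cc1)CS[C@@H](C)CCC2(OC)OC | intermediate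
31 | ten-membered cyclic sulfone (4S,6S,7R,8S,10R): C1 dimethyl ketal, C6 OPMB, C8 OTBDPS, C12 OTBS | CC(C)(C)[Si](c1ccccc1)(c1ccccc1)O[C@H]1C[C@@]2(C)O[C@]1(C(=C)CO[Si](C)(C)C(C)(C)C)[C@H](OCc1ccc(OC)cc1)CS(=O)(=O)[C@@H](C)CCC2(OC)OC | intermediate
32 | C5 α-bromo sulfone of 31 (C5 epimers) | CC(C)(C)[Si](c1ccccc1)(c1ccccc1)O[C@H]1C[C@@]2(C)O[C@]1(C(=C)CO[Si](C)(C)C(C)(C)C)[C@H](OCc1ccc(OC)cc1)C(Br)S(=O)(=O)[C@@H](C)CCC2(OC)OC | intermediate
33 | cis-fused C4/C5 thiirane 1,1-dioxide (C3 and C6 cis; face not defined) | CC(C)(C)[Si](c1ccccc1)(c1ccccc1)O[C@H]1C[C@@]2(C)O[C@]1(C(=C)CO[Si](C)(C)C(C)(C)C)[C@H](OCc1ccc(OC)cc1)C3C(C)(CCC2(OC)OC)S3(=O)=O | intermediate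
34 | Z-oxonene (4Z,6R,7R,8S,10R), 11-oxabicyclo[6.2.1]undecene core with C1 dimethyl ketal, C6 OPMB, C8 OTBDPS, C12 OTBS | CC(C)(C)[Si](c1ccccc1)(c1ccccc1)O[C@H]1C[C@@]2(C)O[C@]1(C(=C)CO[Si](C)(C)C(C)(C)C)[C@H](OCc1ccc(OC)cc1)/C=C(C)\CCC2(OC)OC | intermediate
35 | Z-oxonene C1 ketone (C6 OPMB, C8 OTBDPS, C12 OTBS) | CC(C)(C)[Si](c1ccccc1)(c1ccccc1)O[C@H]1C[C@@]2(C)O[C@]1(C(=C)CO[Si](C)(C)C(C)(C)C)[C@H](OCc1ccc(OC)cc1)/C=C(C)\CCC2=O | intermediate
36 | Z-oxonene C1 ketone with free (6R) allylic alcohol | CC(C)(C)[Si](c1ccccc1)(c1ccccc1)O[C@H]1C[C@@]2(C)O[C@]1(C(=C)CO[Si](C)(C)C(C)(C)C)[C@H](O)/C=C(C)\CCC2=O | intermediate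
37 | (4R,5S,6R,7R,8S,10R) cis epoxy alcohol (C8 OTBDPS, C12 OTBS) | CC(C)(C)[Si](c1ccccc1)(c1ccccc1)O[C@H]1C[C@@]2(C)O[C@]1(C(=C)CO[Si](C)(C)C(C)(C)C)[C@H](O)[C@@H]3O[C@]3(C)CCC2=O | intermediate
38 | epoxy diol (C6–OH and C12–OH free, C8 OTBDPS) | CC(C)(C)[Si](c1ccccc1)(c1ccccc1)O[C@H]1C[C@@]2(C)O[C@]1(C(=C)CO)[C@H](O)[C@@H]3O[C@]3(C)CCC2=O | intermediate
39 | C12 enal with free C6–OH | CC(C)(C)[Si](c1ccccc1)(c1ccccc1)O[C@H]1C[C@@]2(C)O[C@]1(C(=C)C=O)[C@H](O)[C@@H]3O[C@]3(C)CCC2=O | intermediate
40 | spiro lactol (C12 hemiacetal epimers) | CC(C)(C)[Si](c1ccccc1)(c1ccccc1)O[C@H]1C[C@@]2(C)O[C@@]13C(=C)C(O)O[C@@H]3[C@@H]1O[C@]1(C)CCC2=O | intermediate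
41 | spiro α-methylene-γ-lactone with C8 OTBDPS (4R,5S,6R,7R,8S,10R) | CC(C)(C)[Si](c1ccccc1)(c1ccccc1)O[C@H]1C[C@@]2(C)O[C@@]13C(=C)C(=O)O[C@@H]3[C@@H]1O[C@]1(C)CCC2=O | intermediate
42 | spiro lactone with free C8 alcohol (4R,5S,6R,7S,8S,10R) | O[C@H]1C[C@@]2(C)O[C@@]13C(=C)C(=O)O[C@@H]3[C@@H]1O[C@]1(C)CCC2=O | intermediate
43 | methacrylic anhydride | C=C(C)C(=O)OC(=O)C(C)=C | starting material
44 | CNP0241021.1 (4R,5S,6R,7S,8S,10R) | C=C(C)C(=O)O[C@H]1C[C@@]2(C)O[C@@]13C(=C)C(=O)O[C@@H]3[C@@H]1O[C@]1(C)CCC2=O | target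

**Step count.** Total: 29 steps. Longest linear sequence: 25 steps (steps 1–4, 7–10, 13–29, from (R)-citramalic acid).

**Steps most likely to fail**

1. Step 22 (key step). What may go wrong: β-elimination of the C6 PMB oxide from the C5 carbanion, or a second bromination at C5 before the C4 proton is removed, so that sulfur is not extruded cleanly. The fallback places the halogen before the sulfone exists and away from C6. It sets out from sulfide 30: N-chlorosuccinimide in CH2Cl2 should chlorinate the more substituted α-carbon (C4) by a Pummerer-type pathway to give the α-chloro sulfide F1. mCPBA at −20 °C should then oxidise it to the α-chloro sulfone F2. KOt-Bu in THF at −78 → 0 °C then brings about the classical base-only Ramberg–Bäcklund reaction (C5 deprotonation, displacement of the tertiary chloride, loss of SO2), and the route is rejoined at 34.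

2. Step 20. What may go wrong: slow SN2 attack at the β-branched, β-oxygenated primary C5 lets intermolecular alkylation and disulfide formation win over ring closure. The fallback exchanges the roles of the two carbons. It sets out from alcohol 25: a Mitsunobu reaction with thioacetic acid gives the C5 thioacetate F3. Buffered HF·pyridine removes the triethylsilyl group to give the C5 thioacetate with free C4 alcohol F4, and MsCl/Et3N gives the (4R) mesylate F5. Cs2CO3 in degassed MeOH–THF at high dilution releases the primary thiolate, which should displace the unhindered secondary mesylate with inversion. The route is rejoined at sulfide 30, with the same (4S) configuration.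

3. Step 14. What may go wrong: poor facial selectivity or stalled turnover, because the alkene carries a bulky cis substituent and the diol product binds titanium. The fallback uses reagent control without a metal alkoxide. It sets out from dienol 21: Shi epoxidation (D-fructose-derived ketone, Oxone, K2CO3 buffer, MeCN–dimethoxymethane, 0 °C) is expected to attack the same face of the electron-rich trisubstituted C6=C7 bond. This is the face it takes in (R,R)-selective epoxidation of trans-disubstituted and trisubstituted alkenes, and it should give epoxy alcohol 22. CSA then closes the tetrahydrofuran and the route is rejoined at diol 23. This fallback makes no compound outside the list (F0).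

**Further compounds**

F1 | step 22 | α-chloro sulfide (chlorine on C4, both epimers) | CC(C)(C)[Si](c1ccccc1)(c1ccccc1)O[C@H]1C[C@@]2(C)O[C@]1(C(=C)CO[Si](C)(C)C(C)(C)C)[C@H](OCc1ccc(OC)cc1)CSC(C)(Cl)CCC2(OC)OC
F2 | step 22 | α-chloro sulfone (chlorine on C4, both epimers) | CC(C)(C)[Si](c1ccccc1)(c1ccccc1)O[C@H]1C[C@@]2(C)O[C@]1(C(=C)CO[Si](C)(C)C(C)(C)C)[C@H](OCc1ccc(OC)cc1)CS(=O)(=O)C(C)(Cl)CCC2(OC)OC
F3 | step 20 | C5 thioacetate with (4R) triethylsilyl ether | C[C@@H](O[Si](CC)(CC)CC)CCC(OC)(OC)[C@@]1(C)C[C@H](O[Si](c2ccccc2)(c2ccccc2)C(C)(C)C)[C@@](O1)(C(=C)CO[Si](C)(C)C(C)(C)C)[C@H](OCc2ccc(OC)cc2)CSC(C)=O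
F4 | step 20 | C5 thioacetate with free (4R) alcohol | C[C@@H](O)CCC(OC)(OC)[C@@]1(C)C[C@H](O[Si](c2ccccc2)(c2ccccc2)C(C)(C)C)[C@@](O1)(C(=C)CO[Si](C)(C)C(C)(C)C)[C@H](OCc2ccc(OC)cc2)CSC(C)=O
F5 | step 20 | C5 thioacetate with (4R) mesylate | C[C@@H](OS(C)(=O)=O)CCC(OC)(OC)[C@@]1(C)C[C@H](O[Si](c2ccccc2)(c2ccccc2)C(C)(C)C)[C@@](O1)(C(=C)CO[Si](C)(C)C(C)(C)C)[C@H](OCc2ccc(OC)cc2)CSC(C)=O
F0 | step 14 | none | none
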